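The 6 questions are one question put at 3 times: in a closed flask of substrate and coupling partner, what holds most of the charge at the end, and how much? You can answer what holds most with a single time read from the earlier runs.

| flask | substrate | coupling partner | remark | time |
|---|---|---|---|---|
| north-west | 0.68 M | 0.50 M | run made earlier |  |
| west | 0.68 M | 1.1 M | run made earlier |  |
| south-west | 1 M | 0.748 M | run made earlier |  |
| alder | 0.68 M | 0.748 M |  | 3.0 h |
| elm | 0.68 M | 0.748 M |  | 4.0 h |
| larch | 0.68 M | 0.748 M |  | 5.0 h |

| run | time / h | product / % | intermediate A / % | substrate / % | intermediate B / % | intermediate C / % |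
|---|---|---|---|---|---|---|
| north-west | 0.200 | 0 | 1.5 | 92.1 | 3.9 | 2.3 |
| north-west | 0.667 | 0.5 | 1.2 | 77.3 | 11.4 | 9.6 |
| north-west | 1.00 | 0.4 | 1.2 | 67.6 | 14.9 | 15.0 |
| north-west | 1.50 | 0.4 | 1.2 | 56.0 | 19.5 | 21.8 |
| north-west | 2.50 | 0.6 | 0.6 | 37.9 | 25.0 | 33.0 |
| west | 0.200 | 0 | 1.7 | 92.4 | 3.7 | 2.1 |
| west | 0.333 | 0.2 | 1.6 | 88.2 | 6.3 | 4.8 |
| west | 0.667 | 0.1 | 1.5 | 77.1 | 11.0 | 9.9 |
| west | 1.33 | 0.1 | 1.4 | 59.1 | 18.8 | 19.9 |
| west | 2.50 | 0.5 | 1.1 | 37.8 | 25.0 | 33.7 |
| south-west | 0.500 | 0.4 | 2.0 | 82.8 | 8.7 | 7.1 |
| south-west | 1.00 | 0 | 1.5 | 67.7 | 14.8 | 15.1 |
| south-west | 1.33 | 0 | 0.8 | 59.7 | 18.3 | 19.5 |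
| south-west | 2.00 | 0.6 | 1.4 | 46.0 | 23.4 | 27.7 |
| south-west | 2.50 | 0.3 | 1.0 | 37.8 | 25.4 | 33.0 |

(standard deviation of a reading: 0.3 percentage points)

- a reading or a percentage of product counts all its forms, free or not

- which of these there is most of at the end, counted by the substrate in it, alder (intermediate A / intermediate B / substrate / intermediate C)
- which of these there is most of at the end, counted by the substrate in it, elm (intermediate A / intermediate B / substrate / intermediate C)
- which of these there is most of at the end, counted by the substrate in it, larch (intermediate A / intermediate B / substrate / intermediate C)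
- amount of the one of these that there is most of at the end, in percent of the substrate charged, alder
- amount of the one of these that there is most of at the end, in percent of the substrate charged, elm
- amount of the one of these that there is most of at the end, in percent of the substrate charged, larch

Read those runs as a ladder of time scales, fastest first. In the north-west run intermediate A stands at 1.5% by the first reading at 0.200 h and stays at or below that, so you may treat it as a quasi-steady intermediate and leave it out of the count, along with product, which reads 0.6% at 2.50 h. The substrate comes next: the north-west and west runs, the second with twice the coupling partner, read 37.9% and 37.8% at 2.50 h, and the south-west run, with its larger substrate charge, reads 37.8%, so I take one first-order constant k of 0.388 h⁻¹, whose time scale 1/k, 2.58 h, is far longer than that first reading. Slower again, intermediate B gains more slowly than it did early and lags intermediate C, 25.0% against 33.0% at 2.50 h. Slowest is a small shortfall in the balance, 2.5 percentage points in the south-west run at 2.50 h.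

B and that shortfall are then only corrections to one number, the share s of the lost substrate that stands as C, which the north-west run reads as 53.1% at 2.50 h. Holding s fixed, C and the substrate are level when the substrate left is s divided by one plus s, and the logarithm of the inverse of that fraction, divided by k, gives the crossover time t× at which C overtakes the substrate, 2.73 h. Alder, elm and larch are all read later than that, so my answer is C. The share has risen from 46.3% at 1.00 h, so my fixed-share figures, 36.6% for alder and 45.5% for larch, are low ones.

For alder, elm and larch the forecast names intermediate C, intermediate C and intermediate C, at 38.5%, 45.5% and 51%, higher than mine. It takes C by difference, subtracting a growing unseen loss, and it holds B level: “B also drains slowly to C, at about 0.15 /h, so B plateaus near 27%.”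

The simulation gives intermediate C, intermediate C and intermediate C at 37.8%, 44.8% and 49.7% for alder, elm and larch, within the margins of the forecast.

    substrate ⇌ intermediate A (K = 0.890, k = 5.32 × 10⁻⁵ s⁻¹)
    substrate → intermediate B (k = 5.58 × 10⁻⁵ s⁻¹)
    intermediate A → intermediate C (k = 0.00290 s⁻¹)
    intermediate A ⇌ product (K = 0.380, k = 7.28 × 10⁻⁵ s⁻¹)
    intermediate C ⇌ intermediate B (K = 0.112, k = 6.23 × 10⁻⁶ s⁻¹)
    crystals ⇌ product, rate k6*(cs6 - [product]) while solid is left; crystals form when [product] > cs6 (solubility = 0.0510 M, k = 0.00174 s⁻¹)
    intermediate C → decomposed reagent (k = 1.69 × 10⁻⁵ s⁻¹)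

What stands in the flask follows the reading time set against t×: alder, read at 3.0 h, is past 2.73 h, and there C at 37.8% holds most, over 31.2% of substrate, with product at 0.294% and decomposed reagent, the unseen loss, at 3.79%. The same flask stopped at 2.0 h, before t×, still has substrate ahead, 46.0% against 28.1% of C, and the two stand level at 2.69 h.

The readings come from a simulation for an exercise, noise included.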